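**Strategy.** Ring F of the flavone is disconnected at C4af–C4f, C4f–C3f and O1f–C2f, back to an iodinated ring D, an aryl alkyne and CO. Ring D is a 2-substituted phloroglucinol with a local mirror plane through C8f and C5f. With O5f capped as a benzyl ether, its two oxygens flanking C8f are equivalent, so one carbonylative alkyne annulation builds the pyranone with the 8f linkage and leaves O7f as the only free phenol for sulfation. The precursor is the (2R,3S)-trans-3-(4-benzyloxy-2,6-dihydroxy-3-iodophenyl)flavanone tribenzyl ether, made by Negishi coupling, copper-catalysed conjugate arylation and resolution. One hydrogenolysis then unveils all phenols.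

Key step: step 10

**Remarks on the chemistry (assumptions and design choices)**
- Plain locants refer to the flavanone (rings A, B, C); locants with the suffix f refer to the flavone (rings D, F and its aryl ring).
- Ring C of the target is (2R,3S), which is the trans arrangement. Slow rotation about C3–C8f is assumed to give interconverting rotamers only, not a stereo-element to control.
- The aryl hydrogen sulfates 22 and 23 are drawn as free acids. They are assumed to be handled as triethylammonium salts, and the acid form is released on an H+ resin only at the end.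
- A racemate is written as its two enantiomers joined by a dot.
- O5f is carried as a benzyl ether, not a silyl ether. It is smaller beside the iodide, inert to the amine base, and falls in the final hydrogenolysis, so no separate desilylation is needed.
- Catalytic asymmetric conjugate arylation is not used on the 3-arylchromone. Migratory insertion would put the metal on C3, which is shielded on both faces by the ortho substituents of the perpendicular ring D. A copper-catalysed addition (metal at C2) followed by resolution is chosen as the dependable way to the single enantiomer.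

**Route**

Step 1
Reactants: 1 2',4',6'-trihydroxyacetophenone
Product: 2 ring A ketone (1-[2,4-bis(benzyloxy)-6-hydroxyphenyl]ethan-1-one)
Conditions: BnBr (2.1 equiv), K2CO3 (2.2 equiv), DMF, rt
Reagents that add atoms: benzyl bromide, BrCc1ccccc1
Why: Williamson etherification: with two equivalents of benzyl bromide the para phenol and one ortho phenol are alkylated, while the remaining ortho phenol is held in a hydrogen bond to the acetyl carbonyl and stays free.

Step 2
Reactants: 2 ring A ketone
Product: 4 iodochromone (5,7-bis(benzyloxy)-3-iodo-4H-chromen-4-one), via enaminone 3 (not isolated)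
Conditions: Me2NCH(OMe)2, toluene, 95 °C; evaporate; I2 (2 equiv), CHCl3, rt
Reagents that add atoms: N,N-dimethylformamide dimethyl acetal, COC(OC)N(C)C; iodine, [I][I]
Why: Condensation of the methyl ketone with the amide acetal gives enaminone 3, and iodine then effects the known enaminone iodocyclisation (iodine attacks the α-carbon, the phenol closes the ring, dimethylamine is lost) to the 3-iodochromone.

Step 3
Reactants: 5 phloroglucinol
Product: 6 3,5-bis(methoxymethoxy)phenol
Conditions: MeOCH2Cl (2.1 equiv), i-Pr2NEt (2.5 equiv), DMF, 0 °C to rt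
Reagents that add atoms: chloromethyl methyl ether, COCCl
Why: Statistical O-alkylation of a symmetric triol with two equivalents of the chloromethyl ether; the bis-ether is separated by chromatography and the mono- and tris-ethers are recycled after acid hydrolysis.

Step 4
Reactants: 6 3,5-bis(methoxymethoxy)phenol
Product: 7 ring D ether (1-(benzyloxy)-3,5-bis(methoxymethoxy)benzene)
Conditions: BnBr (1.1 equiv), K2CO3, DMF, rt
Reagents that add atoms: benzyl bromide, BrCc1ccccc1
Why: Williamson etherification of the one remaining phenol; the acetals are inert to carbonate.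

Step 5
Reactants: 7 ring D ether, 4 iodochromone
Product: 10 isoflavone (5,7-bis(benzyloxy)-3-[4-(benzyloxy)-2,6-bis(methoxymethoxy)phenyl]-4H-chromen-4-one), via aryllithium 8 (not isolated), via arylzinc chloride 9 (not isolated)
Conditions: 7 (1.3 equiv), n-BuLi, THF, 0 °C; ZnCl2, 0 °C to rt; then 4, Pd2(dba)3 (2 mol %), SPhos (8 mol %), THF, 55 °C
Reagents that add atoms: none
Why: Directed ortho-metalation takes place at the carbon flanked by the two chelating methoxymethoxy groups, transmetalation gives the arylzinc chloride, and Negishi coupling with the iodoenone at zerovalent palladium bearing a bulky biarylphosphine tolerates the two ortho substituents.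

Step 6
Reactants: 10 isoflavone, 11 [4-(benzyloxy)phenyl]magnesium bromide (commercial THF solution)
Product: 13 racemic trans-flavanone (rac-(2R,3S)-5,7-bis(benzyloxy)-2-[4-(benzyloxy)phenyl]-3-[4-(benzyloxy)-2,6-bis(methoxymethoxy)phenyl]-2,3-dihydro-4H-chromen-4-one), via silyl enol ether 12 (not isolated)
Conditions: 11 (2.5 equiv), CuBr·SMe2 (20 mol %), Me3SiCl (3 equiv), THF, −40 to 0 °C; then 1 M aq citric acid, THF, 0 °C; then Et3N, MeOH, rt
Reagents that add atoms: none
Why: Copper-catalysed, Me3SiCl-accelerated conjugate addition of the aryl Grignard reagent to the chromone places the metal at the open C2 and not at the shielded C3, the enolate is trapped as silyl enol ether 12, and hydrolysis followed by amine equilibration of the enolisable C3 should give the diequatorial trans isomer as a racemate (C2 is set without facial control, C3 under thermodynamic control).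

Step 7
Reactants: 13 racemic trans-flavanone
Product: 14 (2R,3S)-flavanone ((2R,3S)-5,7-bis(benzyloxy)-2-[4-(benzyloxy)phenyl]-3-[4-(benzyloxy)-2,6-bis(methoxymethoxy)phenyl]-2,3-dihydro-4H-chromen-4-one)
Conditions: preparative SFC on immobilised amylose tris(3,5-dimethylphenylcarbamate), CO2–i-PrOH, 35 °C
Reagents that add atoms: none
Why: Chromatographic resolution on a chiral stationary phase selects the (2R,3S) enantiomer, whose assignment is to be confirmed by electronic circular dichroism or by X-ray analysis of iodide 16; the antipode can be racemised by base (opening and reclosure of ring C) and recycled.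

Step 8
Reactants: 14 (2R,3S)-flavanone
Product: 15 diol ((2R,3S)-5,7-bis(benzyloxy)-2-[4-(benzyloxy)phenyl]-3-[4-(benzyloxy)-2,6-dihydroxyphenyl]-2,3-dihydro-4H-chromen-4-one)
Conditions: HCl (1.25 M in MeOH), THF, 35 °C
Reagents that add atoms: none
Why: Acid-catalysed acetal exchange with methanol removes both aryl methoxymethyl ethers, while benzyl ethers and the chromanone survive dilute acid near room temperature, where cyclodehydration of the ortho-hydroxyaryl ketone to a benzofuran is not expected.

Step 9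
Reactants: 15 diol
Product: 16 iodide ((2R,3S)-5,7-bis(benzyloxy)-2-[4-(benzyloxy)phenyl]-3-[4-(benzyloxy)-2,6-dihydroxy-3-iodophenyl]-2,3-dihydro-4H-chromen-4-one)
Conditions: N-iodosuccinimide (1.0 equiv), CH2Cl2–MeCN, −30 to 0 °C, dark
Reagents that add atoms: N-iodosuccinimide, O=C1CCC(=O)N1I
Why: Electrophilic aromatic iodination goes to ring D, the only ring with free phenols, at one of its two equivalent CH positions (ortho to one hydroxyl, para to the other), and one equivalent of reagent at low temperature should hold it at the mono-iodide.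

Step 10
Reactants: 16 iodide, 17 1-(benzyloxy)-4-ethynylbenzene, 18 carbon monoxide
Product: 21 biflavonoid phenol ((2R,3S)-5,7-bis(benzyloxy)-2-[4-(benzyloxy)phenyl]-3-{5-(benzyloxy)-2-[4-(benzyloxy)phenyl]-7-hydroxy-4-oxo-4H-chromen-8-yl}-2,3-dihydro-4H-chromen-4-one), via ynone 19 (not isolated), via enaminone 20 (not isolated)
Conditions: PdCl2(PPh3)2 (5 mol %), CO (1 atm), 17 (1.5 equiv), Et2NH (5 equiv), DMF, 40 °C, no copper
Reagents that add atoms: none
Why: PdCl2(PPh3)2 is reduced in the flask to zerovalent palladium, which inserts into the C4af–I bond; CO insertion gives the aroyl–palladium species, the amine-deprotonated alkyne is transferred, and reductive elimination forms C4af–C4f and C4f–C3f in ynone 19. Diethylamine then adds to the ynone to give enaminone 20, and the phenol beside the acyl group displaces the amine at C2f, so ring F closes by a net 6-endo-dig oxa-Michael addition–elimination (O1f–C2f). The closest known reaction is the copper-free carbonylative Sonogashira annulation of ortho-iodophenols with terminal alkynes to flavones. No stereocentre is formed: C2 and C3 of ring C are spectators, the enolisable C3 can only relax to the trans arrangement already present, and a secondary amine at 40 °C is chosen to avoid retro-oxa-Michael opening of ring C. The step needs the 8f over the 6f linkage and 6-endo over 5-exo closure: the first is secured because O5f is a benzyl ether and the two oxygens flanking C8f are equivalent through the mirror plane of ring D (C8f, C5f), so the iodine position alone decides which one closes and the other emerges as the sole free phenol O7f; the second is secured by the amine addition–elimination path, which cannot lead to the aurone. Leaving out copper and working under CO should suppress direct alkynylation and benzofuran formation.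

Step 11
Reactants: 21 biflavonoid phenol
Product: 22 sulfate pentabenzyl ether ((2R,3S)-5,7-bis(benzyloxy)-2-[4-(benzyloxy)phenyl]-3-{5-(benzyloxy)-2-[4-(benzyloxy)phenyl]-4-oxo-7-(sulfooxy)-4H-chromen-8-yl}-2,3-dihydro-4H-chromen-4-one; handled as triethylammonium salt)
Conditions: SO3·NMe3 (5 equiv), Et3N (10 equiv), MeCN, 40 °C; Sephadex LH-20
Reagents that add atoms: sulfur trioxide–trimethylamine complex, C[N+](C)(C)S(=O)(=O)[O-]
Why: O-Sulfonation of the only free phenol by the sulfur trioxide–amine complex (standard phenol sulfation); all other oxygens are ethers, and the weak amine base at 40 °C should leave ring C untouched.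

Step 12
Reactants: 22 sulfate pentabenzyl ether
Product: 23 target ((2R,3S)-5,7-dihydroxy-2-(4-hydroxyphenyl)-3-[5-hydroxy-2-(4-hydroxyphenyl)-4-oxo-7-(sulfooxy)-4H-chromen-8-yl]-2,3-dihydro-4H-chromen-4-one)
Conditions: H2 (1 atm), 10% Pd/C, THF–MeOH, rt (substrate as triethylammonium salt); then Dowex 50W (H+ form), MeOH–H2O, 0 °C, lyophilise
Reagents that add atoms: none
Why: Hydrogenolysis cleaves the five benzyl aryl ethers in one operation, while the aryl sulfate (as its ammonium salt), the flavone double bond and the ring C ketone are expected to survive atmospheric hydrogen at room temperature, and C2 and C3 are not touched under these neutral conditions.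

**Compound list**

1 | 2',4',6'-trihydroxyacetophenone | CC(=O)c1c(O)cc(O)cc1O | starting material
2 | ring A ketone, 1-[2,4-bis(benzyloxy)-6-hydroxyphenyl]ethan-1-one | CC(=O)c1c(O)cc(OCc2ccccc2)cc1OCc1ccccc1 | intermediate
3 | enaminone, (E)-1-[2,4-bis(benzyloxy)-6-hydroxyphenyl]-3-(dimethylamino)prop-2-en-1-one | CN(C)/C=C/C(=O)c1c(O)cc(OCc2ccccc2)cc1OCc1ccccc1 | intermediate (not isolated)
4 | iodochromone, 5,7-bis(benzyloxy)-3-iodo-4H-chromen-4-one | O=c1c(I)coc2cc(OCc3ccccc3)cc(OCc3ccccc3)c12 | intermediate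
5 | phloroglucinol | Oc1cc(O)cc(O)c1 | starting material
6 | 3,5-bis(methoxymethoxy)phenol | COCOc1cc(O)cc(OCOC)c1 | intermediate
7 | ring D ether, 1-(benzyloxy)-3,5-bis(methoxymethoxy)benzene | COCOc1cc(OCOC)cc(OCc2ccccc2)c1 | intermediate
8 | aryllithium, [4-(benzyloxy)-2,6-bis(methoxymethoxy)phenyl]lithium | [Li]c1c(OCOC)cc(OCc2ccccc2)cc1OCOC | intermediate (not isolated)
9 | arylzinc chloride, [4-(benzyloxy)-2,6-bis(methoxymethoxy)phenyl]zinc chloride | Cl[Zn]c1c(OCOC)cc(OCc2ccccc2)cc1OCOC | intermediate (not isolated)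
10 | isoflavone, 5,7-bis(benzyloxy)-3-[4-(benzyloxy)-2,6-bis(methoxymethoxy)phenyl]-4H-chromen-4-one | O=c1c(-c2c(OCOC)cc(OCc3ccccc3)cc2OCOC)coc2cc(OCc3ccccc3)cc(OCc3ccccc3)c12 | intermediate
11 | [4-(benzyloxy)phenyl]magnesium bromide | Br[Mg]c1ccc(OCc2ccccc2)cc1 | starting material
12 | silyl enol ether, racemic {5,7-bis(benzyloxy)-2-[4-(benzyloxy)phenyl]-3-[4-(benzyloxy)-2,6-bis(methoxymethoxy)phenyl]-2H-chromen-4-yl}oxy(trimethyl)silane | C[Si](C)(C)OC1=C(c2c(OCOC)cc(OCc3ccccc3)cc2OCOC)C(c2ccc(OCc3ccccc3)cc2)Oc2cc(OCc3ccccc3)cc(OCc3ccccc3)c12 | intermediate (not isolated)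
13 | racemic trans-flavanone, rac-(2R,3S)-5,7-bis(benzyloxy)-2-[4-(benzyloxy)phenyl]-3-[4-(benzyloxy)-2,6-bis(methoxymethoxy)phenyl]-2,3-dihydro-4H-chromen-4-one | O=C1c2c(OCc3ccccc3)cc(OCc3ccccc3)cc2O[C@@H](c2ccc(OCc3ccccc3)cc2)[C@@H]1c1c(OCOC)cc(OCc2ccccc2)cc1OCOC.O=C1c2c(OCc3ccccc3)cc(OCc3ccccc3)cc2O[C@H](c2ccc(OCc3ccccc3)cc2)[C@H]1c1c(OCOC)cc(OCc2ccccc2)cc1OCOC | intermediate
14 | (2R,3S)-5,7-bis(benzyloxy)-2-[4-(benzyloxy)phenyl]-3-[4-(benzyloxy)-2,6-bis(methoxymethoxy)phenyl]-2,3-dihydro-4H-chromen-4-one | O=C1c2c(OCc3ccccc3)cc(OCc3ccccc3)cc2O[C@@H](c2ccc(OCc3ccccc3)cc2)[C@@H]1c1c(OCOC)cc(OCc2ccccc2)cc1OCOC | intermediate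
15 | diol, (2R,3S)-5,7-bis(benzyloxy)-2-[4-(benzyloxy)phenyl]-3-[4-(benzyloxy)-2,6-dihydroxyphenyl]-2,3-dihydro-4H-chromen-4-one | O=C1c2c(OCc3ccccc3)cc(OCc3ccccc3)cc2O[C@@H](c2ccc(OCc3ccccc3)cc2)[C@@H]1c1c(O)cc(OCc2ccccc2)cc1O | intermediate
16 | iodide (key-step precursor), (2R,3S)-5,7-bis(benzyloxy)-2-[4-(benzyloxy)phenyl]-3-[4-(benzyloxy)-2,6-dihydroxy-3-iodophenyl]-2,3-dihydro-4H-chromen-4-one | O=C1c2c(OCc3ccccc3)cc(OCc3ccccc3)cc2O[C@@H](c2ccc(OCc3ccccc3)cc2)[C@@H]1c1c(O)cc(OCc2ccccc2)c(I)c1O | intermediate
17 | 1-(benzyloxy)-4-ethynylbenzene | C#Cc1ccc(OCc2ccccc2)cc1 | starting material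
18 | carbon monoxide | [C-]#[O+] | starting material
19 | ynone, (2R,3S)-5,7-bis(benzyloxy)-2-[4-(benzyloxy)phenyl]-3-{4-(benzyloxy)-3-[3-(4-(benzyloxy)phenyl)prop-2-ynoyl]-2,6-dihydroxyphenyl}-2,3-dihydro-4H-chromen-4-one | O=C1c2c(OCc3ccccc3)cc(OCc3ccccc3)cc2O[C@@H](c2ccc(OCc3ccccc3)cc2)[C@@H]1c1c(O)cc(OCc2ccccc2)c(C(=O)C#Cc2ccc(OCc3ccccc3)cc2)c1O | intermediate (not isolated)
20 | enaminone, (2R,3S)-5,7-bis(benzyloxy)-2-[4-(benzyloxy)phenyl]-3-{4-(benzyloxy)-3-[3-(4-(benzyloxy)phenyl)-3-(diethylamino)prop-2-enoyl]-2,6-dihydroxyphenyl}-2,3-dihydro-4H-chromen-4-one (alkene geometry not fixed) | O=C1c2c(OCc3ccccc3)cc(OCc3ccccc3)cc2O[C@@H](c2ccc(OCc3ccccc3)cc2)[C@@H]1c1c(O)cc(OCc2ccccc2)c(C(=O)C=C(N(CC)CC)c2ccc(OCc3ccccc3)cc2)c1O | intermediate (not isolated)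
21 | biflavonoid phenol (key-step product), (2R,3S)-5,7-bis(benzyloxy)-2-[4-(benzyloxy)phenyl]-3-{5-(benzyloxy)-2-[4-(benzyloxy)phenyl]-7-hydroxy-4-oxo-4H-chromen-8-yl}-2,3-dihydro-4H-chromen-4-one | O=C1c2c(OCc3ccccc3)cc(OCc3ccccc3)cc2O[C@@H](c2ccc(OCc3ccccc3)cc2)[C@@H]1c1c(O)cc(OCc2ccccc2)c2c(=O)cc(-c3ccc(OCc4ccccc4)cc3)oc12 | intermediate
22 | sulfate pentabenzyl ether, (2R,3S)-5,7-bis(benzyloxy)-2-[4-(benzyloxy)phenyl]-3-{5-(benzyloxy)-2-[4-(benzyloxy)phenyl]-4-oxo-7-(sulfooxy)-4H-chromen-8-yl}-2,3-dihydro-4H-chromen-4-one | O=C1c2c(OCc3ccccc3)cc(OCc3ccccc3)cc2O[C@@H](c2ccc(OCc3ccccc3)cc2)[C@@H]1c1c(OS(=O)(=O)O)cc(OCc2ccccc2)c2c(=O)cc(-c3ccc(OCc4ccccc4)cc3)oc12 | intermediate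
23 | (2R,3S)-5,7-dihydroxy-2-(4-hydroxyphenyl)-3-[5-hydroxy-2-(4-hydroxyphenyl)-4-oxo-7-(sulfooxy)-4H-chromen-8-yl]-2,3-dihydro-4H-chromen-4-one | O=C1c2c(O)cc(O)cc2O[C@@H](c2ccc(O)cc2)[C@@H]1c1c(OS(=O)(=O)O)cc(O)c2c(=O)cc(-c3ccc(O)cc3)oc12 | target

**Totals**

Total step count: 12. Longest linear sequence: 10 steps (1 → 2 → 4 → 10 → 13 → 14 → 15 → 16 → 21 → 22 → 23; the branch from 5 is equally long).

**The three steps most likely to fail**

1. Step 10. Under the amine, ring C may open by retro-oxa-Michael elimination from the C3 enolate, which would erode the C2 configuration. Oxidative addition and CO insertion at an iodide crowded by the sp3-linked ring C may also be slow enough for proto-deiodination or direct alkynylation to compete. The fallback builds ring F while the flavanone unit is still a flat chromone without stereocentres; it sets out from 10 and comes back at 21. The methoxymethyl ethers of 10 are cleaved (HCl, MeOH–THF) to the isoflavone diol 5,7-bis(benzyloxy)-3-[4-(benzyloxy)-2,6-dihydroxyphenyl]-4H-chromen-4-one F1. One equivalent of N-iodosuccinimide gives the mono-iodide 5,7-bis(benzyloxy)-3-[4-(benzyloxy)-2,6-dihydroxy-3-iodophenyl]-4H-chromen-4-one F2. The same copper-free carbonylative annulation with 17 and 18 (PdCl2(PPh3)2, Et2NH, DMF; any amine adduct of the chromone reverts on acidic work-up) gives the chromone–flavone 5,7-bis(benzyloxy)-3-{5-(benzyloxy)-2-[4-(benzyloxy)phenyl]-7-hydroxy-4-oxo-4H-chromen-8-yl}-4H-chromen-4-one F3. Copper-catalysed addition of 11 (one further equivalent is consumed by the phenol) to the unsubstituted C2 of the chromone under the conditions of step 6 gives the racemic trans biflavonoid phenol F4. The 2-aryl-substituted flavone is the poorer acceptor. Chiral SFC as in step 7 returns 21.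

2. Step 6. C2 of isoflavone 10 is screened by the ortho methoxymethoxy groups of the perpendicular ring D, so the 1,4-addition may stall while 1,2-addition at C4 or recovery of 10 takes over. The fallback forms ring C by condensation instead of addition to it; it sets out from 10 and comes back at 13. Alkaline cleavage of the isoflavone (KOH, aq EtOH, reflux; loss of C2 as formate) gives the deoxybenzoin 1-[2,4-bis(benzyloxy)-6-hydroxyphenyl]-2-[4-(benzyloxy)-2,6-bis(methoxymethoxy)phenyl]ethan-1-one F5. Piperidine-catalysed aldol condensation of F5 with commercial 4-(benzyloxy)benzaldehyde (O=Cc1ccc(OCc2ccccc2)cc1; EtOH, reflux), followed by oxa-Michael closure, is the classical route to trans-2,3-diarylchroman-4-ones and should return 13.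

3. Step 11. O7f lies beside the C8f substituent, so sulfation may stay incomplete, and the ionic monoester may hydrolyse or streak during purification. The fallback introduces the sulfate as a neutral, chromatographable diester; it sets out from 21 and comes back at 22. Treatment of 21 with 2,2,2-trichloroethyl chlorosulfate (ClS(=O)(=O)OCC(Cl)(Cl)Cl; Et3N, DMAP, THF, 0 °C) gives the aryl 2,2,2-trichloroethyl sulfate of 21 F6, purified on silica. Reductive fragmentation with Zn and HCO2NH4 in MeOH–THF at rt unmasks the monoester 22 as its ammonium salt, which enters step 12.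

**Further compounds**

F1 | step 10 | 5,7-bis(benzyloxy)-3-[4-(benzyloxy)-2,6-dihydroxyphenyl]-4H-chromen-4-one | O=c1c(-c2c(O)cc(OCc3ccccc3)cc2O)coc2cc(OCc3ccccc3)cc(OCc3ccccc3)c12
F2 | step 10 | 5,7-bis(benzyloxy)-3-[4-(benzyloxy)-2,6-dihydroxy-3-iodophenyl]-4H-chromen-4-one | O=c1c(-c2c(O)cc(OCc3ccccc3)c(I)c2O)coc2cc(OCc3ccccc3)cc(OCc3ccccc3)c12
F3 | step 10 | 5,7-bis(benzyloxy)-3-{5-(benzyloxy)-2-[4-(benzyloxy)phenyl]-7-hydroxy-4-oxo-4H-chromen-8-yl}-4H-chromen-4-one | O=c1c(-c2c(O)cc(OCc3ccccc3)c3c(=O)cc(-c4ccc(OCc5ccccc5)cc4)oc23)coc2cc(OCc3ccccc3)cc(OCc3ccccc3)c12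
F4 | step 10 | racemic trans biflavonoid phenol (racemate of 21) | O=C1c2c(OCc3ccccc3)cc(OCc3ccccc3)cc2O[C@@H](c2ccc(OCc3ccccc3)cc2)[C@@H]1c1c(O)cc(OCc2ccccc2)c2c(=O)cc(-c3ccc(OCc4ccccc4)cc3)oc12.O=C1c2c(OCc3ccccc3)cc(OCc3ccccc3)cc2O[C@H](c2ccc(OCc3ccccc3)cc2)[C@H]1c1c(O)cc(OCc2ccccc2)c2c(=O)cc(-c3ccc(OCc4ccccc4)cc3)oc12
F5 | step 6 | 1-[2,4-bis(benzyloxy)-6-hydroxyphenyl]-2-[4-(benzyloxy)-2,6-bis(methoxymethoxy)phenyl]ethan-1-one | O=C(Cc1c(OCOC)cc(OCc2ccccc2)cc1OCOC)c1c(O)cc(OCc2ccccc2)cc1OCc1ccccc1
F6 | step 11 | aryl 2,2,2-trichloroethyl sulfate of 21, (2R,3S)-5,7-bis(benzyloxy)-2-[4-(benzyloxy)phenyl]-3-{5-(benzyloxy)-2-[4-(benzyloxy)phenyl]-4-oxo-7-[(2,2,2-trichloroethoxy)sulfonyloxy]-4H-chromen-8-yl}-2,3-dihydro-4H-chromen-4-one | O=C1c2c(OCc3ccccc3)cc(OCc3ccccc3)cc2O[C@@H](c2ccc(OCc3ccccc3)cc2)[C@@H]1c1c(OS(=O)(=O)OCC(Cl)(Cl)Cl)cc(OCc2ccccc2)c2c(=O)cc(-c3ccc(OCc4ccccc4)cc3)oc12
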